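Labdane numbering. Ring A (C1–C5, C10) is cis-fused to ring B: H-5 and the C10 methyl are syn, and C5 lies between the oxygenated C6 and the gem-dimethyl carbon C4. That pattern is the imprint of a Diels–Alder reaction, so everything rests on cutting C1–C10 and C4–C5. One cycloaddition of a C5=C10 enone with the silyl dienol ether of mesityl oxide closes ring A, builds the quaternary carbons C4 and C10 and sets C5 and C10. Its C2 oxygen is an activating group, removed afterwards. The dienophile is a tricyclic spiro-enone (ring B, tetrahydrofuran, lactone) obtained by oxidative dearomatisation of a para-alkylphenol and two methyl conjugate additions.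

Key step: step 11

Remark on the chemistry: the SMILES is read literally, that is with a cis A/B fusion and with H-5, 6-OAc, 8-CH3, the C9–O bond and 10-CH3 all on one face of ring B (5S,6S,8R,9R,10R,13R); labdane numbering is used for all intermediates.

Step 1
Reactants: 1 1-(benzyloxy)-4-(2-bromoethyl)benzene; 2 di-tert-butyl oxalate
Product: 4 tert-butyl 4-[4-(benzyloxy)phenyl]-2-oxobutanoate, via Grignard reagent 3 (not isolated)
Conditions: Mg, THF, rt; then added to 2 (2 equiv), THF, −78 °C; aq NH4Cl
Reagents that add atoms: none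
Why: Grignard acylation, in which the tetrahedral adduct with the bulky oxalate is stable at low temperature, so that addition should stop at the α-keto ester; no stereocentre is formed.

Step 2
Reactants: 5 S-tert-butyl thioacetate
Product: 6 1-(tert-butylsulfanyl)-1-(trimethylsilyloxy)ethene
Conditions: LiN(iPr)2, THF, −78 °C; TMSCl
Reagents that add atoms: chlorotrimethylsilane, C[Si](C)(C)Cl
Why: Kinetic enolisation of the thioester followed by O-silylation (silyl ketene thioacetal formation); no stereocentre is formed.

Step 3
Reactants: 4 tert-butyl 4-[4-(benzyloxy)phenyl]-2-oxobutanoate; 6 1-(tert-butylsulfanyl)-1-(trimethylsilyloxy)ethene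
Product: 8 tert-butyl (2R)-2-{2-[4-(benzyloxy)phenyl]ethyl}-4-(tert-butylsulfanyl)-2-hydroxy-4-oxobutanoate, via silyl ether 7 (not isolated)
Conditions: Cu(OTf)2 (10 mol %), (R,R)-t-Bu-box (11 mol %), THF, −78 °C; then 1 M HCl
Reagents that add atoms: none
Why: Catalytic enantioselective Mukaiyama aldol addition, in which the α-keto ester chelates divalent copper in a square-planar complex whose tert-butyl groups shield one ketone face, so that C14 should add to the open face and set C13 as R.

Step 4
Reactants: 8 tert-butyl (2R)-2-{2-[4-(benzyloxy)phenyl]ethyl}-4-(tert-butylsulfanyl)-2-hydroxy-4-oxobutanoate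
Product: 10 (3R)-3-{2-[4-(benzyloxy)phenyl]ethyl}-3-hydroxyoxolan-2-one, via diol ester 9 (not isolated)
Conditions: LiBH4, Et2O–THF, 0 °C; then TFA, CH2Cl2, rt
Reagents that add atoms: none
Why: Chemoselective hydride reduction followed by acid lactonisation, since LiBH4 should reduce the thioester but not the hindered tert-butyl ester and TFA then unmasks the C16 acid, which closes the five-membered lactone onto the new C15 hydroxyl without touching C13.

Step 5
Reactants: 10 (3R)-3-{2-[4-(benzyloxy)phenyl]ethyl}-3-hydroxyoxolan-2-one
Product: 11 (3R)-3-hydroxy-3-[2-(4-hydroxyphenyl)ethyl]oxolan-2-one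
Conditions: H2 (1 atm), Pd/C, EtOAc, rt
Reagents that add atoms: none
Why: Catalytic hydrogenolysis of the benzyl ether, to which the lactone and the tertiary alcohol are inert, so that C13 is untouched.

Step 6
Reactants: 11 (3R)-3-hydroxy-3-[2-(4-hydroxyphenyl)ethyl]oxolan-2-one
Product: 12 (13R)-spirodienone: ring B as cyclohexa-2,5-dienone (C6=O), spiro at C9 to the tetrahydrofuran (O, C11, C12, C13), which is spiro at C13 to the γ-lactone
Conditions: PhI(OAc)2, (CF3)2CHOH, 0 °C
Reagents that add atoms: none
Why: Oxidative phenol dearomatisation with trivalent iodine (spiroetherification by 5-exo attack of the C13 hydroxyl on the para carbon C9) in a non-nucleophilic fluoroalcohol; C9 is not yet stereogenic because the two enone arms are identical.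

Step 7
Reactants: 12 (13R)-spirodienone
Product: 13 (8R,9R,13R)-8-methyl spiro-enone: C7–C8 saturated, 8-CH3 syn to the ether oxygen, C5=C10 enone retained
Conditions: Me2Zn, Cu(OTf)2 (2 mol %), phosphoramidite from (S)-BINOL and bis[(R)-1-phenylethyl]amine (4 mol %), toluene, −25 °C; aq NH4Cl
Reagents that add atoms: dimethylzinc, C[Zn]C
Why: Copper-catalysed asymmetric conjugate addition that desymmetrises the dienone, with methyl delivered on the face syn to the ether oxygen (the sterically and electronically preferred face of 4-alkoxy-4-alkyl dienones) and the ligand selecting the arm on the C16 side of the tetrahydrofuran, which sets C8 and C9 together.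

Step 8
Reactants: 13 (8R,9R,13R)-8-methyl spiro-enone
Product: 14 C5=C6 trimethylsilyl enol ether with 8-CH3 and 10-CH3 (10-CH3 trans to 8-CH3)
Conditions: MeLi, CuI, Et2O, 0 °C; then 13, TMSCl, −78 °C; Et3N, pentane work-up
Reagents that add atoms: lithium dimethylcuprate, [Li+].C[Cu-]C; chlorotrimethylsilane, C[Si](C)(C)Cl
Why: Gilman cuprate conjugate addition accelerated and trapped by TMSCl, which gives the C5=C6 enol silane regiospecifically, the new C10 centre (axial attack, methyl expected trans to the C8 methyl) being transient and erased in step 9.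

Step 9
Reactants: 14 C5=C6 trimethylsilyl enol ether
Product: 15 (8R,9R,13R)-8,10-dimethyl spiro-enone (C6=O, C5=C10 with methyl on C10)
Conditions: Pd(OAc)2 (1.05 equiv), MeCN, rt
Reagents that add atoms: none
Why: Saegusa–Ito oxidation, in which palladation of the regiodefined enol silane at C5 and β-hydride elimination of H-10 should restore the enone with the methyl now on C10, leaving C8, C9 and C13 untouched.

Step 10
Reactants: 16 mesityl oxide
Product: 17 2-(tert-butyldimethylsilyloxy)-4-methylpenta-1,3-diene
Conditions: LiN(iPr)2, THF, −78 °C; TBSCl, DMPU, −78 °C to rt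
Reagents that add atoms: tert-butyldimethylsilyl chloride, CC(C)(C)[Si](C)(C)Cl
Why: Kinetic deprotonation of the acetyl methyl group of the enone followed by O-silylation gives the cross-conjugated 2-silyloxydiene; no stereocentre is formed.

Step 11
Reactants: 15 (8R,9R,13R)-8,10-dimethyl spiro-enone; 17 2-(tert-butyldimethylsilyloxy)-4-methylpenta-1,3-diene
Product: 19 (5S,8R,9R,10R,13R)-cis-fused 2,6-diketone with ring A closed, via silyl enol ether cycloadduct 18 (not isolated)
Conditions: 17 (4 equiv), AlBr3–AlMe3 (5:1, 3 equiv of Al), toluene–CH2Cl2, −20 to 0 °C; then 1 M HCl, THF, rt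
Reagents that add atoms: none
Why: The aluminium Lewis acid binds the C6 carbonyl of 15, the nucleophilic CH2 terminus of 17 (future C1) attacks the β-carbon C10, and the aluminium enolate carbon C5 then collapses on the dimethyl-substituted end (C4) of the silyloxyallyl cation, that is a strongly asynchronous [4+2] cycloaddition whose stepwise limit is a Mukaiyama–Michael/Michael sequence. The closest known reaction type is the Diels–Alder reaction of hindered 2-silyloxy-1,3-dienes bearing a disubstituted terminus with β-substituted cyclohexenones under AlBr3–AlMe3 promotion. Ring A (C1, C2, C3, C4, C5, C10) is the only ring closed, intermolecularly through the two bonds C1–C10 and C4–C5 added suprafacially across C5=C10. C10 is controlled by the half-chair of 15 with the C8 methyl pseudo-equatorial and the C9–O bond pseudo-axial, in which axial attack comes from the face anti to the ether oxygen and trans to the C8 methyl, leaving the C10 methyl syn to the ether oxygen. C5 follows from suprafacial addition (H-5 cis to the C10 methyl) and is also the thermodynamic epimer, because the trans-fused isomer would hold the C8 and C10 methyls 1,3-diaxial, so the acidic work-up should correct any leakage. The step needs regioselectivity, secured by the matched para effect of the C2 silyloxy group and ortho effect of the dimethyl terminus, and chemoselectivity, secured because 15 has a single enone and both ether carbons (C9 next to the complexed enone, C13 next to the lactone carbonyl) resist ionisation.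

Step 12
Reactants: 19 (5S,8R,9R,10R,13R)-cis-fused 2,6-diketone
Product: 21 (5S,8R,9R,10R,13R)-9,13-epoxy-6-oxolabdan-16,15-olide (cis A/B), via tosylhydrazone 20 (not isolated)
Conditions: TsNHNH2 (1.05 equiv), EtOH, 40 °C; evaporate; catecholborane, CHCl3, −10 °C; NaOAc·3H2O, reflux
Reagents that add atoms: none
Why: Tosylhydrazone formation and hydride reduction (Caglioti-type deoxygenation), in which only the open C2 ketone should condense because the C6 ketone is shielded by C4 and C10, and hydroboration of C=N followed by loss of sulfinate and N2 leaves CH2 without changing any stereocentre.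

Step 13
Reactants: 21 (5S,8R,9R,10R,13R)-9,13-epoxy-6-oxolabdan-16,15-olide
Product: 22 (5S,6S,8R,9R,10R,13R)-9,13-epoxy-6-hydroxylabdan-16,15-olide (6-OH equatorial, cis to H-5)
Conditions: SmI2, H2O, THF, rt
Reagents that add atoms: none
Why: Single-electron ketyl reduction, which like dissolving-metal reductions should give the thermodynamically preferred equatorial alcohol (hydrides would attack the open face and give the axial epimer), while five-membered lactones are not reduced by SmI2–H2O without an amine.

Step 14
Reactants: 22 (5S,6S,8R,9R,10R,13R)-9,13-epoxy-6-hydroxylabdan-16,15-olide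
Product: 23 (5S,6S,8R,9R,10R,13R)-6-acetoxy-9,13-epoxylabdan-16,15-olide (CNP0081177.1)
Conditions: Ac2O, DMAP, pyridine, rt
Reagents that add atoms: acetic anhydride, CC(=O)OC(C)=O
Why: DMAP-catalysed acetylation of the secondary alcohol, which proceeds with retention at C6 and leaves all other centres untouched.

Compound list
1 | 1-(benzyloxy)-4-(2-bromoethyl)benzene | BrCCc1ccc(OCc2ccccc2)cc1 | starting material
2 | di-tert-butyl oxalate | CC(C)(C)OC(=O)C(=O)OC(C)(C)C | starting material
3 | 2-[4-(benzyloxy)phenyl]ethylmagnesium bromide | Br[Mg]CCc1ccc(OCc2ccccc2)cc1 | intermediate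
4 | tert-butyl 4-[4-(benzyloxy)phenyl]-2-oxobutanoate | CC(C)(C)OC(=O)C(=O)CCc1ccc(OCc2ccccc2)cc1 | intermediate
5 | S-tert-butyl thioacetate | CC(=O)SC(C)(C)C | starting material
6 | 1-(tert-butylsulfanyl)-1-(trimethylsilyloxy)ethene | C=C(O[Si](C)(C)C)SC(C)(C)C | intermediate
7 | O-trimethylsilyl ether of aldol adduct 8 | C(c1ccccc1)Oc1ccc(CC[C@](C(=O)OC(C)(C)C)(CC(=O)SC(C)(C)C)O[Si](C)(C)C)cc1 | intermediate
8 | tert-butyl (2R)-2-{2-[4-(benzyloxy)phenyl]ethyl}-4-(tert-butylsulfanyl)-2-hydroxy-4-oxobutanoate | C(c1ccccc1)Oc1ccc(CC[C@](C(=O)OC(C)(C)C)(CC(=O)SC(C)(C)C)O)cc1 | intermediate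
9 | tert-butyl (2R)-2-{2-[4-(benzyloxy)phenyl]ethyl}-2,4-dihydroxybutanoate | C(c1ccccc1)Oc1ccc(CC[C@](C(=O)OC(C)(C)C)(CCO)O)cc1 | intermediate
10 | (3R)-3-{2-[4-(benzyloxy)phenyl]ethyl}-3-hydroxyoxolan-2-one | C(c1ccccc1)Oc1ccc(CC[C@]2(CCOC2=O)O)cc1 | intermediate
11 | (3R)-3-hydroxy-3-[2-(4-hydroxyphenyl)ethyl]oxolan-2-one | Oc1ccc(CC[C@]2(CCOC2=O)O)cc1 | intermediate
12 | (13R)-spirodienone (cyclohexa-2,5-dienone, tetrahydrofuran and γ-lactone joined by the spiro atoms C9 and C13) | O=C1C=CC2(CC[C@]3(CCOC3=O)O2)C=C1 | intermediate
13 | (8R,9R,13R)-8-methyl spiro-enone, 8-CH3 syn to the ether oxygen | O=C1C[C@@H](C)[C@]2(CC[C@]3(CCOC3=O)O2)C=C1 | intermediate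
14 | C5=C6 trimethylsilyl enol ether, 10-CH3 trans to 8-CH3 | C[Si](C)(C)OC=1C[C@@H](C)[C@]2(CC[C@]3(CCOC3=O)O2)[C@H](C)C=1 | intermediate
15 | (8R,9R,13R)-8,10-dimethyl spiro-enone | O=C1C[C@@H](C)[C@]2(CC[C@]3(CCOC3=O)O2)C(C)=C1 | intermediate
16 | mesityl oxide | CC(=O)C=C(C)C | starting material
17 | 2-(tert-butyldimethylsilyloxy)-4-methylpenta-1,3-diene | C=C(O[Si](C)(C)C(C)(C)C)C=C(C)C | intermediate
18 | cycloadduct, C2=C3 tert-butyldimethylsilyl enol ether, cis A/B | O=C1C[C@@H](C)[C@]2(CC[C@]3(CCOC3=O)O2)[C@]2(C)CC(O[Si](C)(C)C(C)(C)C)=CC(C)(C)[C@H]12 | intermediate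
19 | (5S,8R,9R,10R,13R)-9,13-epoxy-2,6-dioxolabdan-16,15-olide, cis A/B | O=C1C[C@@H](C)[C@]2(CC[C@]3(CCOC3=O)O2)[C@]2(C)CC(=O)CC(C)(C)[C@H]12 | intermediate
20 | C2 tosylhydrazone of 19 | O=C1C[C@@H](C)[C@]2(CC[C@]3(CCOC3=O)O2)[C@]2(C)CC(=NNS(=O)(=O)c3ccc(C)cc3)CC(C)(C)[C@H]12 | intermediate
21 | (5S,8R,9R,10R,13R)-9,13-epoxy-6-oxolabdan-16,15-olide, cis A/B | O=C1C[C@@H](C)[C@]2(CC[C@]3(CCOC3=O)O2)[C@]2(C)CCCC(C)(C)[C@H]12 | intermediate
22 | (5S,6S,8R,9R,10R,13R)-9,13-epoxy-6-hydroxylabdan-16,15-olide | O[C@H]1C[C@@H](C)[C@]2(CC[C@]3(CCOC3=O)O2)[C@]2(C)CCCC(C)(C)[C@H]12 | intermediate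
23 | (5S,6S,8R,9R,10R,13R)-6-acetoxy-9,13-epoxylabdan-16,15-olide | CC(=O)O[C@H]1C[C@@H](C)[C@]2(CC[C@]3(CCOC3=O)O2)[C@]2(C)CCCC(C)(C)[C@H]12 | target

Total step count: 14. Longest linear sequence: 12 (steps 1, 3–9, 11–14).

Steps most likely to fail

Step 11. The first bond to the congested C10 may form too slowly, so that Lewis-acid-induced oligomerisation or protodesilylation of the diene takes over. The sequence may also stop after the first Michael bond and reopen by retro-Michael cleavage.
- The fallback sets out from 15 and comes back at 21. It closes ring A by one bond instead of two.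
- Commercial 5-bromo-2-methylpent-2-ene takes up HCl (CH2Cl2, 0 °C) to give 5-bromo-2-chloro-2-methylpentane F1.
- Mg in THF inserts into the primary C–Br bond to give (4-chloro-4-methylpentyl)magnesium bromide F2.
- Copper-catalysed conjugate addition to 15 (CuBr·SMe2, TMSCl, THF, −78 °C), again axial and trans to the C8 methyl, gives the chloroalkyl silyl enol ether F3.
- TiCl4 in CH2Cl2 at −78 to −40 °C then ionises the tertiary chloride and C5 attacks the C4 cation (intramolecular Lewis-acid-mediated α-tert-alkylation of a silyl enol ether). This gives 21 directly and makes step 12 unnecessary.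

Step 7. Discrimination between the two diastereotopic enone arms may be insufficient, or methyl transfer from Me2Zn may be too slow.
- The fallback sets out from 12 and comes back at 15. It replaces catalyst control by a convergent use of both arm isomers.
- Achiral Me2CuLi (Et2O, −78 °C) adds syn to the ether oxygen on either arm and gives 13 together with its diastereomer, the 10-methyl arm isomer F4. The two are separated by chromatography.
- 13 goes on through steps 8 and 9.
- F4 already carries its methyl on the future C10. It is dehydrogenated with IBX (DMSO, 70 °C) to the 10-methyl spirodienone F5.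
- Me2CuLi then adds to the unsubstituted arm of F5, syn to the ether oxygen, to give 15.

Step 13. Electron transfer to the α-alkoxy lactone with cleavage of the C13–O bond may compete, or protonation of the reduced C6 centre may be insufficiently selective.
- The fallback sets out from 21 and comes back at 23.
- LiBH(s-Bu)3 (THF, −78 °C) attacks the ketone from the open face and gives the axial 6-epi alcohol F6.
- A Mitsunobu reaction with acetic acid (PPh3, DIAD, toluene) inverts C6 and installs the acetate in the same operation.

Further compounds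
F1 | step 11 | 5-bromo-2-chloro-2-methylpentane | CC(C)(Cl)CCCBr
F2 | step 11 | (4-chloro-4-methylpentyl)magnesium bromide | CC(C)(Cl)CCC[Mg]Br
F3 | step 11 | chloroalkyl silyl enol ether (C5=C6 trimethylsilyl enol ether, C10 bearing methyl and 4-chloro-4-methylpentyl) | C[Si](C)(C)OC=1C[C@@H](C)[C@]2(CC[C@]3(CCOC3=O)O2)[C@](C)(CCCC(C)(C)Cl)C=1
F4 | step 7 | 10-methyl arm isomer (C5–C10 saturated, 10-CH3 syn to the ether oxygen, C7=C8 enone) | O=C1C=C[C@]2(CC[C@]3(CCOC3=O)O2)[C@@H](C)C1
F5 | step 7 | 10-methyl spirodienone | O=C1C=C[C@]2(CC[C@]3(CCOC3=O)O2)C(C)=C1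
F6 | step 13 | axial 6-epi alcohol | O[C@@H]1C[C@@H](C)[C@]2(CC[C@]3(CCOC3=O)O2)[C@]2(C)CCCC(C)(C)[C@H]12
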